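The route rests on disconnecting the C2–C1' bond of the 5,7-dihydroxyflavone unit, between its pyranone ring C and ring B, which already carries the genkwanin unit at C3'. The key step exploits the C2–H of a 3-unsubstituted chromone, the most acidic C–H of ring C because it lies next to O1 and β to the C4 carbonyl. Regioselective C2 zincation of 5,7-bis(benzyloxy)chromone and Negishi coupling with the C1' chloride of an 8-arylgenkwanin tribenzyl ether should forge the whole biflavone skeleton at the flavone oxidation level in one operation. The chloride, para to the C4' oxygen, arrives with a commercial boronic acid, and global hydrogenolysis finishes the route.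

Key step: step 5

Remark: the C3'–C8'' biaryl axis has no configuration in the target structure and is treated as stereochemically undefined, so the route has no stereocenter to set.
Remark: TMPZnCl·LiCl (2,2,6,6-tetramethylpiperidinylzinc chloride–lithium chloride) is taken as a purchased THF solution, and 1-(benzyloxy)-2-bromo-4-chlorobenzene, used only in one fallback, is taken as purchasable.

Step 1
Reactants: 1 genkwanin
Product: 2 5,4'-di-O-benzylgenkwanin
Conditions: BnBr, K2CO3, n-Bu4NI (cat.), DMF, 80 °C
Reagents that add atoms: benzyl bromide, BrCc1ccccc1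
Why: Williamson ether synthesis, in which the 4'-phenoxide is alkylated readily and the hydrogen-bonded 5-OH should follow with excess benzyl bromide in hot DMF, while the 7-methyl ether is untouched.

Step 2
Reactants: 2 5,4'-di-O-benzylgenkwanin
Product: 3 8-iodo-5,4'-di-O-benzylgenkwanin
Conditions: NIS, CF3CO2H (cat.), MeCN, 0 °C to rt
Reagents that add atoms: N-iodosuccinimide, O=C1CCC(=O)N1I
Why: Electrophilic aromatic iodination, in which ring A of a 5-O-alkylated 5,7-dioxygenated flavone is the most electron-rich ring and attack should occur at C8 (ortho to 7-OMe, para to 5-OBn), because C6 is buttressed between two alkoxy groups and ring B is deactivated by conjugation with the pyranone.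

Step 3
Reactants: 3 8-iodo-5,4'-di-O-benzylgenkwanin; 4 [2-(benzyloxy)-5-chlorophenyl]boronic acid
Product: 5 8-[2-(benzyloxy)-5-chlorophenyl]-5,4'-di-O-benzylgenkwanin
Conditions: Pd(PPh3)4 (5 mol %), K2CO3, DME/H2O, 85 °C
Reagents that add atoms: none
Why: Suzuki–Miyaura coupling, in which zerovalent palladium with triphenylphosphine inserts into the C8–I bond but not into the aryl chloride, so the tri-ortho-substituted C8–aryl bond should form with the C1' chloride kept for the key step.

Step 4
Reactants: 6 5,7-dihydroxychromone
Product: 7 5,7-bis(benzyloxy)chromone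
Conditions: BnBr, K2CO3, n-Bu4NI (cat.), DMF, 80 °C
Reagents that add atoms: benzyl bromide, BrCc1ccccc1
Why: Williamson ether synthesis as in step 1, with the chelated 5-OH needing the heat; it removes both acidic protons that would quench the zinc base in step 5.

Step 5
Reactants: 7 5,7-bis(benzyloxy)chromone; 5 8-[2-(benzyloxy)-5-chlorophenyl]-5,4'-di-O-benzylgenkwanin
Product: 9 penta-O-benzyl derivative of the target, via chromon-2-ylzinc chloride 8 (not isolated)
Conditions: 7 (1.5 equiv), TMPZnCl·LiCl (1.6 equiv), THF, 25 °C; then 5 (1.0 equiv), Pd(OAc)2 (4 mol %), XPhos (8 mol %), THF, 60 °C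
Reagents that add atoms: none
Why: TMPZnCl·LiCl, a mild zinc amide base free of MgCl2, should remove the C2–H of 7, the most acidic C–H of the pyranone ring (vinylic, next to O1 and β to the C4 carbonyl), and the covalent C–Zn bond of 8 should prevent the ring opening to a phenoxide ynone that lithium bases cause. Zerovalent palladium carrying XPhos then inserts into the C1'–Cl bond of 5, and transmetalation with 8 followed by reductive elimination forms the C2–C1' bond, so the flavone arises directly with no oxidation-state adjustment. The closest known reaction type is the deprotonative C2 zincation of chromones with TMP-zinc bases followed by Negishi cross-coupling with aryl halides, combined with the established Negishi coupling of aryl chlorides under dialkylbiarylphosphine ligands. No ring is closed and no stereocenter is formed. The step needs C2 over C3 metalation, which the higher acidity of C2–H in the absence of a carbonyl-bound Lewis acid and the shielding of the carbonyl by the peri 5-benzyloxy group should secure. It also needs a single reactive carbon–halogen bond, which holds because 5 contains only the one aryl chloride, while the benzyl ethers, the methyl ether and the flavone carbonyl tolerate the organozinc.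

Step 6
Reactants: 9 penta-O-benzyl derivative of the target
Product: 10 target
Conditions: H2 (1 atm), 10% Pd/C, THF/MeOH, rt
Reagents that add atoms: none
Why: Catalytic hydrogenolysis of the five benzyl aryl ethers on zerovalent palladium, in which the aryl methyl ether is inert and the conjugated C2=C3 bonds of flavones are reduced far more slowly than O-benzyl groups are cleaved, so stopping at the end of hydrogen uptake should give the target.

Compound list
1 | genkwanin, 5-hydroxy-2-(4-hydroxyphenyl)-7-methoxy-4H-chromen-4-one | COc1cc(O)c2c(=O)cc(-c3ccc(O)cc3)oc2c1 | starting material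
2 | 5,4'-di-O-benzylgenkwanin, 5-(benzyloxy)-2-[4-(benzyloxy)phenyl]-7-methoxy-4H-chromen-4-one | COc1cc(OCc2ccccc2)c2c(=O)cc(-c3ccc(OCc4ccccc4)cc3)oc2c1 | intermediate
3 | 8-iodo-5,4'-di-O-benzylgenkwanin, 5-(benzyloxy)-2-[4-(benzyloxy)phenyl]-8-iodo-7-methoxy-4H-chromen-4-one | COc1cc(OCc2ccccc2)c2c(=O)cc(-c3ccc(OCc4ccccc4)cc3)oc2c1I | intermediate
4 | [2-(benzyloxy)-5-chlorophenyl]boronic acid | OB(O)c1cc(Cl)ccc1OCc1ccccc1 | starting material
5 | 5-(benzyloxy)-8-[2-(benzyloxy)-5-chlorophenyl]-2-[4-(benzyloxy)phenyl]-7-methoxy-4H-chromen-4-one | COc1cc(OCc2ccccc2)c2c(=O)cc(-c3ccc(OCc4ccccc4)cc3)oc2c1-c1cc(Cl)ccc1OCc1ccccc1 | intermediate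
6 | 5,7-dihydroxychromone, 5,7-dihydroxy-4H-chromen-4-one | O=c1ccoc2cc(O)cc(O)c12 | starting material
7 | 5,7-bis(benzyloxy)chromone, 5,7-bis(benzyloxy)-4H-chromen-4-one | O=c1ccoc2cc(OCc3ccccc3)cc(OCc3ccccc3)c12 | intermediate
8 | [5,7-bis(benzyloxy)-4-oxo-4H-chromen-2-yl]zinc chloride (as its LiCl complex in THF) | O=c1cc([Zn]Cl)oc2cc(OCc3ccccc3)cc(OCc3ccccc3)c12 | intermediate
9 | 5-(benzyloxy)-8-{2-(benzyloxy)-5-[5,7-bis(benzyloxy)-4-oxo-4H-chromen-2-yl]phenyl}-2-[4-(benzyloxy)phenyl]-7-methoxy-4H-chromen-4-one | COc1cc(OCc2ccccc2)c2c(=O)cc(-c3ccc(OCc4ccccc4)cc3)oc2c1-c1cc(-c2cc(=O)c3c(OCc4ccccc4)cc(OCc4ccccc4)cc3o2)ccc1OCc1ccccc1 | intermediate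
10 | target | COc1cc(O)c2c(=O)cc(-c3ccc(O)cc3)oc2c1-c1cc(-c2cc(=O)c3c(O)cc(O)cc3o2)ccc1O | target

Total step count: 6. Longest linear sequence: 5 steps (steps 1, 2, 3, 5 and 6; step 4 is the one-step side branch).

Steps most likely to fail

Step 5. The zincation may be slow or may compete with metalation at C3, or oxidative addition into the electron-rich aryl chloride may lag so that the zinc reagent is merely protonated back to 7 on work-up. The fallback sets out from 5 and comes back at 9. Miyaura borylation of the chloride (bis(pinacolato)diboron, Pd2(dba)3, XPhos, KOAc, dioxane, 100 °C) should give 5-(benzyloxy)-8-[2-(benzyloxy)-5-(4,4,5,5-tetramethyl-1,3,2-dioxaborolan-2-yl)phenyl]-2-[4-(benzyloxy)phenyl]-7-methoxy-4H-chromen-4-one F1. An oxidative boron–Heck coupling of F1 with 7 under divalent palladium (Pd(OCOCF3)2, 5-nitro-1,10-phenanthroline, O2 1 atm, DMSO, 100 °C) then arylates the chromone at C2. Carbopalladation places the aryl group at C2, and β-hydride elimination (or dehydrogenation of any flavanone formed by protonation) restores the C2=C3 bond to give 9.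

Step 3. Oxidative addition and transmetalation at the doubly ortho-flanked C8–I bond may be slow, so that protodeboronation of the ortho-alkoxy boronic acid and reductive loss of iodine take over. The fallback sets out from 3 and comes back at 5, replacing the boronic acid by a more nucleophilic organozinc that cannot protodeboronate. Magnesium insertion into 1-(benzyloxy)-2-bromo-4-chlorobenzene (Mg, LiCl, THF, 0 °C) should give [2-(benzyloxy)-5-chlorophenyl]magnesium bromide F2. Transmetalation with ZnCl2 gives [2-(benzyloxy)-5-chlorophenyl]zinc chloride F3, and Negishi coupling of F3 with 3 (Pd(PPh3)4, THF, 60 °C) should give 5 with the aryl chloride untouched.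

Step 6. Over-reduction of the C2=C3 bonds may compete with cleavage of the last benzyl ethers, or partly deprotected material may precipitate on the catalyst and stop the reaction. The fallback sets out from 9 and comes back at 10 by a non-reductive Lewis acid cleavage: BCl3 with pentamethylbenzene as benzyl cation scavenger, CH2Cl2, −78 °C. This should remove all five benzyl groups while the 7''-methyl ether, which is not peri to a carbonyl, survives; no new compound arises (F0).

Further compounds
F1 | step 5 | 5-(benzyloxy)-8-[2-(benzyloxy)-5-(4,4,5,5-tetramethyl-1,3,2-dioxaborolan-2-yl)phenyl]-2-[4-(benzyloxy)phenyl]-7-methoxy-4H-chromen-4-one | COc1cc(OCc2ccccc2)c2c(=O)cc(-c3ccc(OCc4ccccc4)cc3)oc2c1-c1cc(B2OC(C)(C)C(C)(C)O2)ccc1OCc1ccccc1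
F2 | step 3 | [2-(benzyloxy)-5-chlorophenyl]magnesium bromide | Br[Mg]c1cc(Cl)ccc1OCc1ccccc1
F3 | step 3 | [2-(benzyloxy)-5-chlorophenyl]zinc chloride | Cl[Zn]c1cc(Cl)ccc1OCc1ccccc1
F0 | step 6 | none | none
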